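**Plan**

- Retrosynthesis: the ketone between ring B and the 2,4-dimethoxyphenyl ring is traced back to a silyl-protected carbinol and the C1 methylene to a lactone carbonyl, which uncovers a 3-substituted 6,7-dimethoxyisocoumarin.
- The isocoumarin is cut at C4–C4a, C8a–C1 and O2–C3 at once into 4,5-dimethoxybenzyne, a terminal propargylic silyl ether and CO2.
- This is possible because C4a and C8a are adjacent carbons of ring A (the dimethoxybenzene) that carry C4 and C1 of ring B (the pyran ring). The 6,7-dimethoxy pattern makes the two aryne carbons mirror images, so only one regioisomer can form.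
- Forward: ring A and the 2,4-dimethoxyphenyl ring are bought, the alkyne is made in two steps, ring B closes in step 3, C1 goes from C=O to CH2 in two steps, and desilylation and oxidation finish the route.
- Stereochemistry: the target has no stereocentre; the carbinol carbon is carried as a racemate and becomes the ketone in the last step.

Key step: step 3

Remark: the lactol carbon of 10 is an inconsequential mixture of epimers that is removed in step 5. IPrCuCl stands for chloro[1,3-bis(2,6-diisopropylphenyl)imidazol-2-ylidene]copper. Compound 5 is taken to be purchased.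

**Route**

Step 1
Reactants: 1 2,4-dimethoxybenzaldehyde; 2 ethynylmagnesium bromide
Product: 3 1-(2,4-dimethoxyphenyl)prop-2-yn-1-ol (racemic)
Conditions: HC≡CMgBr (1.3 equiv), THF, 0 °C to rt; aq NH4Cl
Reagents that add atoms: ethynylmagnesium bromide (compound 2), C#C[Mg]Br
Why: Grignard 1,2-addition of an alkynyl nucleophile to an aromatic aldehyde is reliable, and the new carbinol centre forms as a racemate, which is acceptable because step 7 oxidises it.

Step 2
Reactants: 3 1-(2,4-dimethoxyphenyl)prop-2-yn-1-ol
Product: 4 tert-butyl{[1-(2,4-dimethoxyphenyl)prop-2-yn-1-yl]oxy}dimethylsilane (racemic)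
Conditions: TBSCl (1.2 equiv), imidazole (2.5 equiv), DMF, 0 °C to rt
Reagents that add atoms: tert-butyldimethylsilyl chloride (TBSCl), CC(C)(C)[Si](C)(C)Cl
Why: Silylation of a secondary alcohol with TBSCl and imidazole (Corey protocol) should proceed through the N-silylimidazolium species and masks the hydroxyl against the base, the copper carboxylate and the hydride reagents of steps 3 to 5.

Step 3
Reactants: 4 tert-butyl{[1-(2,4-dimethoxyphenyl)prop-2-yn-1-yl]oxy}dimethylsilane; 5 4,5-dimethoxy-2-(trimethylsilyl)phenyl trifluoromethanesulfonate; 6 carbon dioxide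
Product: 9 3-[(tert-butyldimethylsilyloxy)(2,4-dimethoxyphenyl)methyl]-6,7-dimethoxy-1H-isochromen-1-one (racemic), via 4,5-dimethoxybenzyne 7 (not isolated), via cesium 2-alkynylbenzoate 8 (not isolated)
Conditions: 5 (1.5 equiv), IPrCuCl (10 mol %), CsF (3 equiv), Cs2CO3 (1.2 equiv), CO2 (1 atm), MeCN, 80 °C
Reagents that add atoms: carbon dioxide (compound 6), O=C=O
Why: CsF removes the trimethylsilyl group of 5 and expels triflate to give aryne 7, while Cs2CO3 and IPrCuCl (monovalent copper) turn the terminal alkyne of 4 into a copper acetylide that adds across the strained triple bond (C4–C4a); the ortho-alkynyl aryl copper then inserts CO2 (C8a–C1) to give carboxylate 8. Ring B closes by 6-endo-dig attack of the carboxylate oxygen on the copper-activated alkyne at the carbon remote from ring A (O2–C3), and protonation of the C4 vinyl copper releases 9 and returns the catalyst. The closest known reaction type is the copper–carbene-catalysed three-component coupling of arynes, terminal alkynes and CO2 to 3-substituted isocoumarins, applied here to a propargylic silyl ether. No stereocentre is created, and the racemic carbinol carbon of 4 is a spectator. The step needs acetylide addition and CO2 uptake to outrun protonation of the aryl copper, which the CO2 atmosphere and the slow release of 7 by sparingly soluble CsF should favour, and it needs 6-endo over 5-exo closure, which π-activation by the carbene-bound copper (as opposed to attack of a free carboxylate) should provide. Aryne regiochemistry is no issue, because the mirror plane through the C6–C7 and C4a–C8a bonds makes the two aryne carbons equivalent.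

Step 4
Reactants: 9 3-[(tert-butyldimethylsilyloxy)(2,4-dimethoxyphenyl)methyl]-6,7-dimethoxy-1H-isochromen-1-one
Product: 10 3-[(tert-butyldimethylsilyloxy)(2,4-dimethoxyphenyl)methyl]-6,7-dimethoxy-1H-isochromen-1-ol (mixture of epimers at C1)
Conditions: iBu2AlH (1.2 equiv), CH2Cl2, −78 °C; aq potassium sodium tartrate
Reagents that add atoms: none
Why: Partial reduction of a lactone to the lactol with iBu2AlH should stop at the tetrahedral aluminium hemiacetal at −78 °C, the silyl and aryl ethers are inert, and the C1 configuration is irrelevant because step 5 turns this carbon into CH2.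

Step 5
Reactants: 10 3-[(tert-butyldimethylsilyloxy)(2,4-dimethoxyphenyl)methyl]-6,7-dimethoxy-1H-isochromen-1-ol
Product: 12 tert-butyl[(6,7-dimethoxy-1H-isochromen-3-yl)(2,4-dimethoxyphenyl)methoxy]dimethylsilane (racemic), via 2-benzopyrylium ion 11 (not isolated)
Conditions: Et3SiH (3 equiv), BF3·OEt2 (1.5 equiv), CH2Cl2, −78 °C; Et3N, then aq NaHCO3
Reagents that add atoms: none
Why: In this ionic hydrogenation of a lactol, BF3 ionises the C1 hydroxyl to the aromatic 2-benzopyrylium ion 11 and Et3SiH delivers hydride to C1, the position whose attack keeps ring A benzenoid; the low temperature and the basic quench should leave the benzylic silyl ether and the enol ether untouched.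

Step 6
Reactants: 12 tert-butyl[(6,7-dimethoxy-1H-isochromen-3-yl)(2,4-dimethoxyphenyl)methoxy]dimethylsilane
Product: 13 (6,7-dimethoxy-1H-isochromen-3-yl)(2,4-dimethoxyphenyl)methanol (racemic)
Conditions: TBAF (1.2 equiv), THF, 0 °C; water work-up, Et3N-treated silica
Reagents that add atoms: none
Why: Fluoride-mediated desilylation is driven by the strong Si–F bond and runs under basic conditions, which the acid-sensitive enol ether and the allylic, benzylic carbinol should tolerate.

Step 7
Reactants: 13 (6,7-dimethoxy-1H-isochromen-3-yl)(2,4-dimethoxyphenyl)methanol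
Product: 14 (6,7-dimethoxy-1H-isochromen-3-yl)(2,4-dimethoxyphenyl)methanone (CNP0233831.0)
Conditions: MnO2 (activated, excess), CH2Cl2, rt
Reagents that add atoms: none
Why: MnO2 oxidation is selective for allylic and benzylic alcohols under neutral conditions, so the doubly activated carbinol should give the ketone while the C1 methylene and the enol ether stay intact, and the only stereocentre of the route is removed.

**Compound list**

1 | 2,4-dimethoxybenzaldehyde | COc1ccc(C=O)c(OC)c1 | starting material
2 | ethynylmagnesium bromide | C#C[Mg]Br | starting material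
3 | 1-(2,4-dimethoxyphenyl)prop-2-yn-1-ol (racemic) | COc1ccc(C(O)C#C)c(OC)c1 | intermediate
4 | tert-butyl{[1-(2,4-dimethoxyphenyl)prop-2-yn-1-yl]oxy}dimethylsilane (racemic) | COc1ccc(C(C#C)O[Si](C)(C)C(C)(C)C)c(OC)c1 | intermediate
5 | 4,5-dimethoxy-2-(trimethylsilyl)phenyl trifluoromethanesulfonate | COc1cc(OS(=O)(=O)C(F)(F)F)c(cc1OC)[Si](C)(C)C | starting material
6 | carbon dioxide | O=C=O | starting material
7 | 4,5-dimethoxybenzyne | COC1=CC#CC=C1OC | intermediate
8 | cesium 2-[3-(tert-butyldimethylsilyloxy)-3-(2,4-dimethoxyphenyl)prop-1-yn-1-yl]-4,5-dimethoxybenzoate (racemic; in exchange with its IPrCu carboxylate) | COc1ccc(C(O[Si](C)(C)C(C)(C)C)C#Cc2cc(OC)c(OC)cc2C(=O)[O-])c(OC)c1.[Cs+] | intermediate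
9 | 3-[(tert-butyldimethylsilyloxy)(2,4-dimethoxyphenyl)methyl]-6,7-dimethoxy-1H-isochromen-1-one (racemic) | COc1ccc(C(O[Si](C)(C)C(C)(C)C)C2=Cc3cc(OC)c(OC)cc3C(=O)O2)c(OC)c1 | intermediate
10 | 3-[(tert-butyldimethylsilyloxy)(2,4-dimethoxyphenyl)methyl]-6,7-dimethoxy-1H-isochromen-1-ol (mixture of epimers) | COc1ccc(C(O[Si](C)(C)C(C)(C)C)C2=Cc3cc(OC)c(OC)cc3C(O)O2)c(OC)c1 | intermediate
11 | 3-[(tert-butyldimethylsilyloxy)(2,4-dimethoxyphenyl)methyl]-6,7-dimethoxyisochromenylium hydroxytrifluoroborate | COc1ccc(C(O[Si](C)(C)C(C)(C)C)c2cc3cc(OC)c(OC)cc3c[o+]2)c(OC)c1.O[B-](F)(F)F | intermediate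
12 | tert-butyl[(6,7-dimethoxy-1H-isochromen-3-yl)(2,4-dimethoxyphenyl)methoxy]dimethylsilane (racemic) | COc1ccc(C(O[Si](C)(C)C(C)(C)C)C2=Cc3cc(OC)c(OC)cc3CO2)c(OC)c1 | intermediate
13 | (6,7-dimethoxy-1H-isochromen-3-yl)(2,4-dimethoxyphenyl)methanol (racemic) | COc1ccc(C(O)C2=Cc3cc(OC)c(OC)cc3CO2)c(OC)c1 | intermediate
14 | (6,7-dimethoxy-1H-isochromen-3-yl)(2,4-dimethoxyphenyl)methanone | COc1ccc(C(=O)C2=Cc3cc(OC)c(OC)cc3CO2)c(OC)c1 | target

**Count**

Total steps: 7. Longest linear sequence: 7 steps (1 to 14); aryne precursor 5 and CO2 enter in step 3.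

**Steps most likely to fail**

Step 3. The carboxylate may close 5-exo to an alkylidene phthalide, the aryl copper may be protonated before it takes up CO2, or fluoride may strip the silyl ether at the temperature needed.
- The fallback builds ring B stepwise and sets out from 4.
- Sonogashira coupling of 4 with purchased methyl 2-bromo-4,5-dimethoxybenzoate (COc1cc(Br)c(cc1OC)C(=O)OC; PdCl2(PPh3)2, CuI, Et3N, 60 °C) should give methyl 2-[3-(tert-butyldimethylsilyloxy)-3-(2,4-dimethoxyphenyl)prop-1-yn-1-yl]-4,5-dimethoxybenzoate F1.
- Electrophilic iodolactonisation of F1 with I2 in CH2Cl2, which closes such esters 6-endo with loss of the ester methyl group, should give 3-[(tert-butyldimethylsilyloxy)(2,4-dimethoxyphenyl)methyl]-4-iodo-6,7-dimethoxy-1H-isochromen-1-one F2.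
- Radical hydrodeiodination of F2 (Bu3SnH, AIBN, toluene, 80 °C) comes back to the route at 9.

Step 5. BF3 may ionise the doubly activated benzylic silyl ether so that hydride removes the oxygen, or the enol ether may be protonated and reduced on to the isochroman.
- The fallback moves the ionic reduction to the end, when no ionisable silyl ether is left, and sets out from 10.
- MeOH with catalytic PPTS at 0 °C should give the methyl acetal tert-butyl[(2,4-dimethoxyphenyl)(1,6,7-trimethoxy-1H-isochromen-3-yl)methoxy]dimethylsilane F3.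
- TBAF in THF should free (2,4-dimethoxyphenyl)(1,6,7-trimethoxy-1H-isochromen-3-yl)methanol F4.
- MnO2 in CH2Cl2 should give (2,4-dimethoxyphenyl)(1,6,7-trimethoxy-1H-isochromen-3-yl)methanone F5.
- Et3SiH with BF3·OEt2 at −78 °C then reduces the acetal carbon through the acyl-substituted 2-benzopyrylium ion and comes back to the route at 14.

Step 4. The aluminium hemiacetal may collapse, because the enolate is a good leaving group, and be reduced further, or the lactol may open to the keto aldehyde on work-up and condense with itself.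
- The fallback accepts the ring opening and sets out from 9.
- Exhaustive reduction with LiAlH4 (THF, 0 °C; ethyl acetate, then aq potassium sodium tartrate) keeps the ketone masked as its aluminium enolate until work-up and should give 1-(tert-butyldimethylsilyloxy)-1-(2,4-dimethoxyphenyl)-3-[2-(hydroxymethyl)-4,5-dimethoxyphenyl]propan-2-one F6.
- Cyclodehydration of F6 with catalytic PPTS (toluene, 4 Å molecular sieves, 60 °C), through the cyclic hemiketal, gives the enol ether conjugated with ring A and comes back to the route at 12.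

**Further compounds**

F1 | step 3 | methyl 2-[3-(tert-butyldimethylsilyloxy)-3-(2,4-dimethoxyphenyl)prop-1-yn-1-yl]-4,5-dimethoxybenzoate | COc1ccc(C(O[Si](C)(C)C(C)(C)C)C#Cc2cc(OC)c(OC)cc2C(=O)OC)c(OC)c1
F2 | step 3 | 3-[(tert-butyldimethylsilyloxy)(2,4-dimethoxyphenyl)methyl]-4-iodo-6,7-dimethoxy-1H-isochromen-1-one | COc1ccc(C(O[Si](C)(C)C(C)(C)C)C2=C(I)c3cc(OC)c(OC)cc3C(=O)O2)c(OC)c1
F3 | step 5 | tert-butyl[(2,4-dimethoxyphenyl)(1,6,7-trimethoxy-1H-isochromen-3-yl)methoxy]dimethylsilane | COc1ccc(C(O[Si](C)(C)C(C)(C)C)C2=Cc3cc(OC)c(OC)cc3C(OC)O2)c(OC)c1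
F4 | step 5 | (2,4-dimethoxyphenyl)(1,6,7-trimethoxy-1H-isochromen-3-yl)methanol | COc1ccc(C(O)C2=Cc3cc(OC)c(OC)cc3C(OC)O2)c(OC)c1
F5 | step 5 | (2,4-dimethoxyphenyl)(1,6,7-trimethoxy-1H-isochromen-3-yl)methanone | COc1ccc(C(=O)C2=Cc3cc(OC)c(OC)cc3C(OC)O2)c(OC)c1
F6 | step 4 | 1-(tert-butyldimethylsilyloxy)-1-(2,4-dimethoxyphenyl)-3-[2-(hydroxymethyl)-4,5-dimethoxyphenyl]propan-2-one | COc1ccc(C(O[Si](C)(C)C(C)(C)C)C(=O)Cc2cc(OC)c(OC)cc2CO)c(OC)c1
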